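**Retrosynthetic overview**

1. Locants: ring A a1(CMe2)–a2(CHBr)–a3–a4(CHOH)–a5(CMe); ring B b1(C–OH, bonded to a5)–b2–b3–b4(CMe)–b5(C–OH)–b6; ring C b4–c1(CHBr)–c2–c3–c4(CMe–OH)–b5. The strategy rests on the trans-fused rings B/C: quaternary b4 sits beside the heteroatom-bearing c1, and the fusion atoms b4 and b5 are joined by the four-atom link b6–b1–b2–b3 that holds the carbinol b1, which is the pattern of a 1,7,9-decatriene.
2. Key disconnection: b4–b5 and c1–c2 by an intramolecular Diels–Alder reaction of the (E)-nitroalkene b4(Me)=c1–NO2 with the (E)-diene b5=c4(Me)–c3=c2. Afterwards nitro → c1 ketone → axial alcohol → equatorial bromide, and c3=c4 → c4=b5 → α-epoxide → trans-diaxial c4/b5 diol.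
3. Triene: b1 is made from an allyl ketone on a5 and a Grignard reagent that carries b2–b3–b4 as a masked methyl ketone, added under chelation by the a4 hydroxyl. The allyl group is extended to the diene by cross-metathesis and methylenation; the nitroalkene comes from the methyl ketone and nitromethane.
4. Ring A from (+)-borneol: oxidation at C5, Baeyer–Villiger cleavage of C4–C5 (C4 becomes a2), double inversion at a2 to the bromide, and excision of the old C5 so that C6 becomes the b1 carbonyl.
5. Ring order: A from the chiral pool, then B and C together in the key step.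

Key step: step 16

Remark 1: α and β are the faces of the decalin, β being the face of the b4 methyl group; in ring A "cis" means the face that carries the a5 side chain (b1).
Remark 2: the hindered secondary TBS ether (a4) and tertiary TES ether (b1) are assumed to survive the mild or brief acid of steps 14, 17 and 22.

**Route**

Step 1
Reactants: 1 (+)-borneol
Product: 2 (+)-bornyl acetate
Conditions: Ac2O, pyridine, DMAP (cat.), CH2Cl2, rt
Reagents that add atoms: acetic anhydride CC(=O)OC(C)=O
Why: DMAP-catalysed acylation of the endo alcohol gives the acetate needed for the chromium oxidation and touches no stereocentre.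

Step 2
Reactants: 2 (+)-bornyl acetate
Product: 3 5-oxobornyl acetate
Conditions: CrO3, AcOH/Ac2O, 90 °C
Reagents that add atoms: chromium trioxide O=[Cr](=O)=O
Why: Chromium trioxide oxidation of bornyl acetate is the known remote C–H oxidation that takes place at the C5 methylene, across the ring from the acetoxy group.

Step 3
Reactants: 3 5-oxobornyl acetate
Product: 4 bridged δ-lactone acetate
Conditions: mCPBA, NaHCO3, CH2Cl2, rt
Reagents that add atoms: 3-chloroperbenzoic acid OOC(=O)c1cccc(Cl)c1
Why: Baeyer–Villiger oxidation in which the more substituted bridgehead carbon C4 migrates with retention, so the new a2–O bond is cis to the CH2 on a5.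

Step 4
Reactants: 4 bridged δ-lactone acetate
Product: 6 cis-hydroxy γ-lactone, via lithium dihydroxy carboxylate 5 (not isolated)
Conditions: LiOH, THF/H2O, rt; then 2 M HCl, rt
Reagents that add atoms: lithium hydroxide [Li+].[OH-]
Why: Saponification followed by acid-promoted translactonisation closes the strain-free cis-fused γ-lactone onto the adjacent a4 hydroxyl, which should be favoured over the bridged δ-lactone and frees the a2 hydroxyl.

Step 5
Reactants: 6 cis-hydroxy γ-lactone
Product: 8 trans-hydroxy γ-lactone, via trans chloroacetate 7 (not isolated)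
Conditions: ClCH2CO2H, PPh3, DIAD, toluene, 0 °C to rt; then K2CO3 (cat.), MeOH, 0 °C
Reagents that add atoms: chloroacetic acid OC(=O)CCl
Why: Mitsunobu inversion (chloroacetic acid variant for hindered alcohols) brings the carboxylate in from the convex face, and mild methanolysis of the chloroacetate leaves the a2 alcohol trans to the lactone ring.

Step 6
Reactants: 8 trans-hydroxy γ-lactone
Product: 9 bromo γ-lactone
Conditions: CBr4, PPh3, CH2Cl2, 0 °C to reflux
Reagents that add atoms: carbon tetrabromide BrC(Br)(Br)Br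
Why: Appel reaction with SN2 inversion at the cyclopentyl carbon next to the gem-dimethyl carbon puts bromine cis to a4–O and to the a5 side chain, as in the target.

Step 7
Reactants: 9 bromo γ-lactone; 10 allyl bromide
Product: 12 α-allyl bromo lactone, via lithium enolate 11 (not isolated)
Conditions: LiN(i-Pr)2, THF, −78 °C; then 10, DMPU, −78 to −20 °C
Reagents that add atoms: none
Why: Lactone enolate alkylation on the convex face; the configuration of the new centre does not matter because this carbon becomes the b1 carbonyl.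

Step 8
Reactants: 12 α-allyl bromo lactone
Product: 14 α-allyl-α-hydroxy bromo lactone, via potassium enolate 13 (not isolated)
Conditions: KN(SiMe3)2, THF, −78 °C; then 2-(phenylsulfonyl)-3-phenyloxaziridine, −78 °C
Reagents that add atoms: 2-(phenylsulfonyl)-3-phenyloxaziridine O=S(=O)(c1ccccc1)N1OC1c1ccccc1
Why: Enolate hydroxylation with an N-sulfonyloxaziridine installs the oxygen that becomes the b1 carbonyl oxygen.

Step 9
Reactants: 14 α-allyl-α-hydroxy bromo lactone
Product: 16 hydroxy allyl ketone, via allyl triol 15 (not isolated)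
Conditions: LiBH4, THF/MeOH, 0 °C to rt; then NaIO4, THF/H2O, rt
Reagents that add atoms: none
Why: Hydride reduction of the lactone and periodate (Malaprade) cleavage of the tertiary–primary 1,2-diol remove the old C5 as formaldehyde, leave the allyl ketone at b1 and release the a4 hydroxyl.

Step 10
Reactants: 16 hydroxy allyl ketone; 17 2-(2-bromoethyl)-2-methyl-1,3-dioxolane
Product: 19 b1 diol ketal, via Grignard reagent 18 (not isolated)
Conditions: 17, Mg, THF, rt; then LaCl3·2LiCl, 16, THF, −20 to 0 °C (3 equiv of 18)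
Reagents that add atoms: none
Why: Lanthanide-promoted Grignard 1,2-addition suppresses enolisation of the β,γ-unsaturated ketone, and the a4 alkoxide chelates the carbonyl in a ring cis-fused to ring A so that the nucleophile enters from the convex face (that of the a5 methyl, away from a1), which sets b1 as in the target; adding allyl to the other ketone would give the b1 epimer.

Step 11
Reactants: 19 b1 diol ketal
Product: 21 bis-silyl ether, via mono-TBS ether 20 (not isolated)
Conditions: TBSOTf (1.1 equiv), 2,6-lutidine, CH2Cl2, −78 to 0 °C; then TESOTf, 0 to 40 °C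
Reagents that add atoms: tert-butyldimethylsilyl triflate CC(C)(C)[Si](C)(C)OS(=O)(=O)C(F)(F)F; triethylsilyl triflate CC[Si](CC)(CC)OS(=O)(=O)C(F)(F)F
Why: Silylation with silyl triflates, the secondary a4 hydroxyl taking TBS first and the hindered tertiary b1 hydroxyl then taking the smaller TES group, which must be in place to stop hemiketal and oxa-Michael ring closure once the ketone and nitroalkene are present.

Step 12
Reactants: 21 bis-silyl ether; 22 methacrolein
Product: 23 (E)-enal
Conditions: 22 (excess), second-generation Hoveyda–Grubbs catalyst, RuCl2(SIMes)(=CH-C6H4-2-O-i-Pr) (5 mol%), CH2Cl2, 40 °C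
Reagents that add atoms: none
Why: Olefin cross-metathesis of the only terminal alkene with the 1,1-disubstituted enal gives the trisubstituted (E)-enal under thermodynamic control.

Step 13
Reactants: 23 (E)-enal
Product: 24 (E)-diene ketal
Conditions: Ph3PCH3Br, KOt-Bu, THF, 0 °C
Reagents that add atoms: methyltriphenylphosphonium bromide C[P+](c1ccccc1)(c1ccccc1)c1ccccc1.[Br-]
Why: Wittig methylenation of the aldehyde, the only free carbonyl, gives the 1,3-diene without changing the geometry of the trisubstituted double bond.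

Step 14
Reactants: 24 (E)-diene ketal
Product: 25 diene methyl ketone
Conditions: PPTS, acetone/H2O, 45 °C
Reagents that add atoms: water O
Why: Acid-catalysed ketal hydrolysis (transketalisation) mild enough for the hindered silyl ethers and the diene unmasks the methyl ketone at b4.

Step 15
Reactants: 25 diene methyl ketone; 26 nitromethane
Product: 28 nitro triene, via nitro alcohol 27 (not isolated)
Conditions: 26 (solvent), 1,1,3,3-tetramethylguanidine (0.3 equiv), rt; then (CF3CO)2O, Et3N, CH2Cl2, −20 °C
Reagents that add atoms: none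
Why: Henry (nitroaldol) addition in neat nitromethane and E1cB elimination of the trifluoroacetate give the conjugated nitroalkene, from which the (E) isomer (nitro cis to methyl) is separated by chromatography while the (Z) isomer is re-equilibrated with base and recycled.

Step 16
Reactants: 28 nitro triene
Product: 29 trans-fused nitro octalin
Conditions: toluene (0.01 M), BHT (cat.), 150 °C, sealed tube
Reagents that add atoms: none
Why: Concerted thermal [4+2] cycloaddition, an intramolecular Diels–Alder reaction of a 1-nitro-1,7,9-decatriene (a known class, here with a β,β-disubstituted nitroalkene), joins the (E)-diene b5=c4(Me)–c3=c2 to the (E)-nitroalkene b4(Me)=c1 and forms b4–b5 and c1–c2. Ring C is the new cyclohexene made directly by the cycloaddition, and ring B is closed at the same time as the four-atom tether b6–b1–b2–b3 folds into a chair. Suprafacial addition to the (E)-nitroalkene keeps nitro and methyl cis (b4 and c1), the nitro-endo, tether-anti transition state places the b5 hydrogen trans to the b4 methyl, and the sense of both relative to b1 follows from the chair in which the quaternary ring-A substituent is equatorial and the silyloxy group axial. The step needs endo selectivity (trans fusion), which the endo preference of the nitro group on an (E)-dienophile should supply, and facial selectivity relative to b1, which the strong equatorial preference of the ring-A substituent should supply. The geminal substitution at b1 (Thorpe–Ingold effect) and the electron-rich 1,2-dialkyl diene should help the hindered dienophile to react.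

Step 17
Reactants: 29 trans-fused nitro octalin
Product: 30 tetrasubstituted-olefin nitro octalin
Conditions: TsOH (anhydrous, cat.), benzene, 70 °C
Reagents that add atoms: none
Why: Acid-catalysed olefin isomerisation through the tertiary c4 cation moves the double bond to the tetrasubstituted c4=b5 position under thermodynamic control; it is done at the nitro stage because a c1 ketone would draw the c3=c4 bond into conjugation.

Step 18
Reactants: 30 tetrasubstituted-olefin nitro octalin
Product: 32 c1 ketone, via sodium nitronate 31 (not isolated)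
Conditions: NaOMe, MeOH/THF, 0 °C; then TiCl3 (aq.), NH4OAc, rt
Reagents that add atoms: water O
Why: Reductive Nef reaction of the nitronate with TiCl3 at buffered pH gives the c1 ketone, sparing the silyl ethers and the olefin, which cannot conjugate across quaternary b4.

Step 19
Reactants: 32 c1 ketone
Product: 33 c1 axial alcohol
Conditions: LiBH(s-Bu)3, THF, −78 to −40 °C
Reagents that add atoms: none
Why: Reduction with a bulky trialkylborohydride, which should attack along the equatorial (β) direction as with 4,4-dimethyl-3-oxo terpenoids because axial approach is blocked by the syn-axial hydrogens at c3 and b3, gives the α (axial) alcohol.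

Step 20
Reactants: 33 c1 axial alcohol
Product: 34 α-epoxy alcohol
Conditions: VO(acac)2 (cat.), t-BuOOH, CH2Cl2, 0 °C to rt
Reagents that add atoms: tert-butyl hydroperoxide CC(C)(C)OO
Why: Hydroxyl-directed vanadium-catalysed epoxidation of the homoallylic alcohol delivers oxygen to the α face of c4=b5, which is also the face away from the axial b4 methyl.

Step 21
Reactants: 34 α-epoxy alcohol
Product: 35 epoxy dibromide
Conditions: CBr4, PPh3, 2,6-lutidine, toluene, rt to 60 °C
Reagents that add atoms: carbon tetrabromide BrC(Br)(Br)Br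
Why: Appel reaction with SN2 inversion turns the axial α alcohol into the equatorial β bromide, the same type of displacement used for 3α-ol to 3β-bromide conversions beside a quaternary carbon in terpenoids.

Step 22
Reactants: 35 epoxy dibromide
Product: 36 bis-silyl neoirietetraol
Conditions: HClO4 (0.3 M aq.), THF, 0 °C
Reagents that add atoms: water O
Why: Acid-catalysed epoxide hydrolysis under the Fürst–Plattner rule, with water attacking tertiary c4 from the β face with inversion while the oxygen stays α on b5, gives the trans-diaxial diol.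

Step 23
Reactants: 36 bis-silyl neoirietetraol
Product: 37 neoirietetraol
Conditions: HF·pyridine, pyridine/THF, 0 °C to rt
Reagents that add atoms: none
Why: Fluoride-mediated desilylation under mildly acidic conditions frees the a4 and b1 hydroxyls without base-induced loss of HBr.

**Compound list**

1 | (+)-borneol, (1R,2S,4R)-1,7,7-trimethylbicyclo[2.2.1]heptan-2-ol | CC1(C)[C@H]2C[C@H](O)[C@]1(C)CC2 | starting material
2 | (+)-bornyl acetate (endo-2-acetate of 1) | CC1(C)[C@H]2C[C@H](OC(C)=O)[C@]1(C)CC2 | intermediate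
3 | 5-oxobornyl acetate (endo-2-acetoxybornan-5-one) | CC1(C)[C@H]2C[C@H](OC(C)=O)[C@]1(C)CC2=O | intermediate
4 | bridged δ-lactone acetate, 6-acetoxy-5,8,8-trimethyl-2-oxabicyclo[3.2.1]octan-3-one; ring oxygen on a2 and acetoxy on a4, both cis to the CH2 on a5 | CC1(C)[C@H]2C[C@H](OC(C)=O)[C@]1(C)CC(=O)O2 | intermediate
5 | lithium dihydroxy carboxylate; ring A with a2-OH, a4-OH and a5-CH2CO2Li all cis | CC1(C)[C@H](O)C[C@H](O)[C@]1(C)CC(=O)[O-].[Li+] | intermediate
6 | cis-hydroxy γ-lactone; cis-fused lactone a4-O-CO-CH2-a5, a2-OH cis to the lactone ring | CC1(C)[C@H](O)C[C@@H]2OC(=O)C[C@]12C | intermediate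
7 | trans chloroacetate; a2-OCOCH2Cl trans to the lactone ring | CC1(C)[C@@H](OC(=O)CCl)C[C@@H]2OC(=O)C[C@]12C | intermediate
8 | trans-hydroxy γ-lactone; a2-OH trans to the lactone ring | CC1(C)[C@@H](O)C[C@@H]2OC(=O)C[C@]12C | intermediate
9 | bromo γ-lactone; a2-Br, a4-O and the a5 CH2 all cis | CC1(C)[C@H](Br)C[C@@H]2OC(=O)C[C@]12C | intermediate
10 | allyl bromide | C=CCBr | starting material
11 | lithium enolate of 9 | CC1(C)[C@H](Br)C[C@@H]2OC([O-])=C[C@]12C.[Li+] | intermediate
12 | α-allyl bromo lactone; allyl on the lactone α-carbon, convex face | CC1(C)[C@H](Br)C[C@@H]2OC(=O)[C@@H](CC=C)[C@]12C | intermediate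
13 | potassium enolate of 12 | CC1(C)[C@H](Br)C[C@@H]2OC([O-])=C(CC=C)[C@]12C.[K+] | intermediate
14 | α-allyl-α-hydroxy bromo lactone; hydroxyl drawn on the convex face, a centre that is destroyed in step 9 | CC1(C)[C@H](Br)C[C@@H]2OC(=O)[C@](O)(CC=C)[C@]12C | intermediate
15 | allyl triol; ring A (a2-Br, a4-OH) with a5-C(OH)(allyl)CH2OH | CC1(C)[C@H](Br)C[C@H](O)[C@]1(C)[C@@](O)(CC=C)CO | intermediate
16 | hydroxy allyl ketone; ring A (a2-Br, a4-OH, a5 side chain all cis) with a5-CO-CH2CH=CH2, the b1 carbonyl | CC1(C)[C@H](Br)C[C@H](O)[C@]1(C)C(=O)CC=C | intermediate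
17 | 2-(2-bromoethyl)-2-methyl-1,3-dioxolane | CC1(CCBr)OCCO1 | starting material
18 | Grignard reagent, 2-(2-methyl-1,3-dioxolan-2-yl)ethylmagnesium bromide | CC1(CC[Mg]Br)OCCO1 | intermediate
19 | b1 diol ketal; b1 carbinol (configured as in the target) carrying ring A, allyl (b6 arm) and CH2CH2C(Me)(OCH2CH2O) (b2-b4 arm), a4-OH free | CC1(C)[C@H](Br)C[C@H](O)[C@]1(C)[C@@](O)(CCC1(C)OCCO1)CC=C | intermediate
20 | mono-TBS ether; 19 with a4-OTBS | CC1(C)[C@H](Br)C[C@H](O[Si](C)(C)C(C)(C)C)[C@]1(C)[C@@](O)(CCC1(C)OCCO1)CC=C | intermediate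
21 | bis-silyl ether; a4-OTBS, b1-OTES | CC1(C)[C@H](Br)C[C@H](O[Si](C)(C)C(C)(C)C)[C@]1(C)[C@@](O[Si](CC)(CC)CC)(CCC1(C)OCCO1)CC=C | intermediate
22 | methacrolein | CC(=C)C=O | starting material
23 | (E)-enal; b6H2-b5H=c4(Me)-CHO | CC1(C)[C@H](Br)C[C@H](O[Si](C)(C)C(C)(C)C)[C@]1(C)[C@@](O[Si](CC)(CC)CC)(CCC1(C)OCCO1)C/C=C(\C)C=O | intermediate
24 | (E)-diene ketal; b6H2-b5H=c4(Me)-c3H=c2H2 | CC1(C)[C@H](Br)C[C@H](O[Si](C)(C)C(C)(C)C)[C@]1(C)[C@@](O[Si](CC)(CC)CC)(CCC1(C)OCCO1)C/C=C(\C)C=C | intermediate
25 | diene methyl ketone; b2H2-b3H2-b4(=O)Me | CC1(C)[C@H](Br)C[C@H](O[Si](C)(C)C(C)(C)C)[C@]1(C)[C@@](O[Si](CC)(CC)CC)(CCC(C)=O)C/C=C(\C)C=C | intermediate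
26 | nitromethane | C[N+](=O)[O-] | starting material
27 | nitro alcohol; b4(OH)(Me)CH2NO2, both epimers at b4 | CC1(C)[C@H](Br)C[C@H](O[Si](C)(C)C(C)(C)C)[C@]1(C)[C@@](O[Si](CC)(CC)CC)(CCC(C)(O)C[N+](=O)[O-])C/C=C(\C)C=C | intermediate
28 | nitro triene; (E)-nitroalkene b4(Me)=c1H-NO2 and (E)-diene on b1, a4-OTBS, b1-OTES | CC1(C)[C@H](Br)C[C@H](O[Si](C)(C)C(C)(C)C)[C@]1(C)[C@@](O[Si](CC)(CC)CC)(CC/C(C)=C/[N+](=O)[O-])C/C=C(\C)C=C | intermediate
29 | trans-fused nitro octalin; b4-Me β, b5-H α, c1-NO2 β, c3=c4, b1-OTES α (axial), ring A equatorial | CC1(C)[C@H](Br)C[C@H](O[Si](C)(C)C(C)(C)C)[C@]1(C)[C@@]1(O[Si](CC)(CC)CC)CC[C@]2(C)[C@@H]([N+](=O)[O-])CC=C(C)[C@H]2C1 | intermediate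
30 | tetrasubstituted-olefin nitro octalin; c4=b5 | CC1(C)[C@H](Br)C[C@H](O[Si](C)(C)C(C)(C)C)[C@]1(C)[C@@]1(O[Si](CC)(CC)CC)CC[C@]2(C)[C@@H]([N+](=O)[O-])CCC(C)=C2C1 | intermediate
31 | sodium nitronate of 30 | CC1(C)[C@H](Br)C[C@H](O[Si](C)(C)C(C)(C)C)[C@]1(C)[C@@]1(O[Si](CC)(CC)CC)CC[C@]2(C)C(=[N+]([O-])[O-])CCC(C)=C2C1.[Na+] | intermediate
32 | c1 ketone; c4=b5 olefin | CC1(C)[C@H](Br)C[C@H](O[Si](C)(C)C(C)(C)C)[C@]1(C)[C@@]1(O[Si](CC)(CC)CC)CC[C@]2(C)C(=O)CCC(C)=C2C1 | intermediate
33 | c1 axial alcohol; c1-OH α | CC1(C)[C@H](Br)C[C@H](O[Si](C)(C)C(C)(C)C)[C@]1(C)[C@@]1(O[Si](CC)(CC)CC)CC[C@]2(C)[C@H](O)CCC(C)=C2C1 | intermediate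
34 | α-epoxy alcohol; c4/b5 epoxide on the α face, c1-OH α | CC1(C)[C@H](Br)C[C@H](O[Si](C)(C)C(C)(C)C)[C@]1(C)[C@@]1(O[Si](CC)(CC)CC)CC[C@]2(C)[C@H](O)CC[C@]3(C)O[C@]23C1 | intermediate
35 | epoxy dibromide; c1-Br β (equatorial), α-epoxide | CC1(C)[C@H](Br)C[C@H](O[Si](C)(C)C(C)(C)C)[C@]1(C)[C@@]1(O[Si](CC)(CC)CC)CC[C@]2(C)[C@@H](Br)CC[C@]3(C)O[C@]23C1 | intermediate
36 | bis-silyl neoirietetraol; c4-OH β, b5-OH α, a4-OTBS, b1-OTES | CC1(C)[C@H](Br)C[C@H](O[Si](C)(C)C(C)(C)C)[C@]1(C)[C@@]1(O[Si](CC)(CC)CC)CC[C@]2(C)[C@@H](Br)CC[C@@](C)(O)[C@@]2(O)C1 | intermediate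
37 | neoirietetraol | CC1(C)[C@H](Br)C[C@H](O)[C@]1(C)[C@@]1(O)CC[C@]2(C)[C@@H](Br)CC[C@@](C)(O)[C@@]2(O)C1 | target

**Step count**

Total step count: 23. Longest linear sequence: 23 steps from 1 (10, 17, 22 and 26 are bought).

**Steps most likely to fail**

Step 16. The cycloaddition at the fully substituted dienophile carbon may be slow enough for the nitroalkene to deconjugate or lose its (E) geometry on heating, and the endo (trans-fusion) selectivity may be incomplete. The fallback replaces the nitro group by a phenylsulfonyl group, which is configurationally stable and tolerates long heating. It sets out from methyl ketone 25: Horner–Wadsworth–Emmons olefination with diethyl (phenylsulfonylmethyl)phosphonate (NaH, THF) should give the (E)-vinyl sulfone triene F1. Its intramolecular Diels–Alder reaction (toluene, 180 °C) should give the sulfonyl octalin F2, and acid isomerisation as in step 17 the tetrasubstituted-olefin sulfone F3. Deprotonation α to sulfur (LiN(i-Pr)2, THF, −78 °C) and oxidation with MoO5·pyridine·HMPA (oxidative desulfonylation) should then give ketone 32, where the route is rejoined.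

Step 17. The equilibration may stop at a mixture of c3=c4 and c4=b5 isomers, the double bond may travel on to b5=b6, or the acid may ionise the tertiary silyl ether at b1. The fallback moves the double bond by hydration and dehydration without strong acid. It sets out from 29: Mukaiyama hydration (Co(acac)2 cat., PhSiH3, O2, i-PrOH) should give the tertiary c4 alcohol F4. Dehydration with methyl N-(triethylammoniosulfonyl)carbamate (Burgess reagent, benzene, 50 °C) should favour the more substituted olefin and give 30, where the route is rejoined; the c3=c4 isomer 29 formed alongside is recycled.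

Step 21. The oxyphosphonium ion at the neopentyl-type c1 may undergo E2 elimination toward c2 or a 1,2-shift of the antiperiplanar b4 methyl, or the epoxide may open, instead of substitution by bromide. The fallback uses a cyclic sulfate tied to the b5 oxygen as the leaving group. It sets out from 34: hydrolysis as in step 22 should give the triol F5, whose syn-diaxial c1/b5 diol is closed with SOCl2 and pyridine (CH2Cl2, −40 °C) to the cyclic sulfite F6 and oxidised (RuCl3 cat., NaIO4, MeCN/H2O) to the cyclic sulfate F7. LiBr (THF/DMF, 50 °C) should open it at the secondary c1 with inversion to the lithium bromo sulfate F8, and mild acid hydrolysis (H2SO4 cat., THF/H2O) should give 36, where the route is rejoined.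

**Further compounds**

F1 | step 16 | (E)-vinyl sulfone triene | CC1(C)[C@H](Br)C[C@H](O[Si](C)(C)C(C)(C)C)[C@]1(C)[C@@](O[Si](CC)(CC)CC)(CC/C(C)=C/S(=O)(=O)c1ccccc1)C/C=C(\C)C=C
F2 | step 16 | trans-fused sulfonyl octalin | CC1(C)[C@H](Br)C[C@H](O[Si](C)(C)C(C)(C)C)[C@]1(C)[C@@]1(O[Si](CC)(CC)CC)CC[C@]2(C)[C@@H](S(=O)(=O)c3ccccc3)CC=C(C)[C@H]2C1
F3 | step 16 | tetrasubstituted-olefin sulfone | CC1(C)[C@H](Br)C[C@H](O[Si](C)(C)C(C)(C)C)[C@]1(C)[C@@]1(O[Si](CC)(CC)CC)CC[C@]2(C)[C@@H](S(=O)(=O)c3ccccc3)CCC(C)=C2C1
F4 | step 17 | tertiary c4 alcohol (both epimers at c4) | CC1(C)[C@H](Br)C[C@H](O[Si](C)(C)C(C)(C)C)[C@]1(C)[C@@]1(O[Si](CC)(CC)CC)CC[C@]2(C)[C@@H]([N+](=O)[O-])CCC(C)(O)[C@H]2C1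
F5 | step 21 | triol with c1-OH α, c4-OH β, b5-OH α | CC1(C)[C@H](Br)C[C@H](O[Si](C)(C)C(C)(C)C)[C@]1(C)[C@@]1(O[Si](CC)(CC)CC)CC[C@]2(C)[C@H](O)CC[C@@](C)(O)[C@@]2(O)C1
F6 | step 21 | c1/b5 cyclic sulfite | CC1(C)[C@H](Br)C[C@H](O[Si](C)(C)C(C)(C)C)[C@]1(C)[C@@]1(O[Si](CC)(CC)CC)CC[C@]2(C)[C@H]3CC[C@@](C)(O)[C@@]2(OS(=O)O3)C1
F7 | step 21 | c1/b5 cyclic sulfate | CC1(C)[C@H](Br)C[C@H](O[Si](C)(C)C(C)(C)C)[C@]1(C)[C@@]1(O[Si](CC)(CC)CC)CC[C@]2(C)[C@H]3CC[C@@](C)(O)[C@@]2(OS(=O)(=O)O3)C1
F8 | step 21 | lithium bromo sulfate (b5 sulfate monoester, c1-Br β) | CC1(C)[C@H](Br)C[C@H](O[Si](C)(C)C(C)(C)C)[C@]1(C)[C@@]1(O[Si](CC)(CC)CC)CC[C@]2(C)[C@@H](Br)CC[C@@](C)(O)[C@@]2(OS(=O)(=O)[O-])C1.[Li+]
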